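**Plan**

1. Retrosynthesis: the ring B quinone goes back to a dibenzyl hydroquinone and the C4 ketone to a silyl-protected carbinol. The heterocycle is then cut at the aryl ether bond O1–C8a, which leaves an open-chain (S)-carbinol at C2 and a bromide at C8a of ring A.
2. The C3–C4 bond is cut next (aldol) into a ring B methyl ketone (from paeonol) and a ring A 2-benzyloxy-6-bromobenzaldehyde.
3. The hexasubstituted ring A comes from 4-methoxy-3,5-dimethylaniline: the amino group places two bromines meta to the methoxy group and is then removed, one bromine becomes the C5 oxygen, and the formyl carbon (C4) enters between oxygen and bromine.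
4. Forward: the aldol joins rings A and B through the C2–C3–C4 chain, the carbinol is silylated, the ketone is reduced, and the pyran ring (the only ring formed) closes by palladium-catalysed O1–C8a coupling. Desilylation, C4 oxidation, debenzylation and hydroquinone oxidation finish the synthesis.
5. Stereochemistry: C2 (S), the only stereocentre, comes from asymmetric transfer hydrogenation of the ring B aryl ketone (step 10). The enabling feature is that O1 lies between the arene carbon C8a of ring A and the benzylic carbon C2 that carries the electron-rich ring B, so closing the ring at C8a never makes or breaks the labile C2–O bond.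

Key step: step 11

Remark: the carbon that becomes C4 is formed racemic in step 8 and carried as a pair of epimers through steps 10 to 12; this is harmless because it is oxidised to the carbonyl in step 13.

**Route**

Step 1
Reactants: 1 2'-hydroxy-4'-methoxyacetophenone (paeonol)
Product: 3 2',5'-dihydroxy-4'-methoxyacetophenone, via aryl potassium sulfate 2 (not isolated)
Conditions: K2S2O8, aq NaOH, 15 °C to rt; then aq HCl, 90 °C
Reagents that add atoms: potassium peroxydisulfate, [K+].[K+].[O-]S(=O)(=O)OOS(=O)(=O)[O-]
Why: Elbs persulfate oxidation, in which the phenoxide of 1 is attacked by peroxydisulfate at the only free carbon para to the phenolic oxygen and acid hydrolysis of the aryl sulfate then releases the hydroquinone.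

Step 2
Reactants: 3 2',5'-dihydroxy-4'-methoxyacetophenone
Product: 4 1-[2,5-bis(benzyloxy)-4-methoxyphenyl]ethan-1-one
Conditions: BnBr, K2CO3, DMF, 60 °C, under N2
Reagents that add atoms: benzyl bromide, BrCc1ccccc1
Why: Williamson ether synthesis that alkylates both phenols, including the one hydrogen-bonded to the acetyl group, with benzyl chosen so that all benzyl ethers of the route fall in one hydrogenolysis at the end.

Step 3
Reactants: 5 4-methoxy-3,5-dimethylaniline
Product: 6 2,6-dibromo-4-methoxy-3,5-dimethylaniline
Conditions: NBS (2.1 equiv), MeCN, 0 °C to rt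
Reagents that add atoms: N-bromosuccinimide, BrN1C(=O)CCC1=O
Why: Electrophilic aromatic bromination steered by the amino group to its two free ortho carbons, which are the positions meta to the methoxy group (the future C5 and C8a) that no oxygen substituent of ring A could activate.

Step 4
Reactants: 6 2,6-dibromo-4-methoxy-3,5-dimethylaniline
Product: 8 1,5-dibromo-3-methoxy-2,4-dimethylbenzene, via arenediazonium hydrogensulfate 7 (not isolated)
Conditions: NaNO2, conc. H2SO4, AcOH, 0–5 °C; then 50% aq H3PO2, 0 °C to rt
Reagents that add atoms: none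
Why: Reductive deamination (diazotisation of the weakly basic dibromoaniline under nitrosylsulfuric acid conditions, then hypophosphorous acid reduction of the diazonium salt) removes the amino group once it has done its directing work.

Step 5
Reactants: 8 1,5-dibromo-3-methoxy-2,4-dimethylbenzene
Product: 11 5-bromo-3-methoxy-2,4-dimethylphenol, via aryllithium 9 (not isolated), via lithium aryltrimethoxyborate 10 (not isolated)
Conditions: n-BuLi (1.0 equiv), THF, −78 °C; B(OMe)3, −78 °C to rt; then AcOH, 30% aq H2O2, 0 °C to rt
Reagents that add atoms: hydrogen peroxide, OO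
Why: Bromine–lithium exchange on one of two equivalent bromides followed by borylation and peroxide oxidation of the aryl–boron bond (aryl migration from boron to oxygen) turns one C–Br into the phenol that becomes the C5 oxygen and keeps the other bromide for C8a.

Step 6
Reactants: 11 5-bromo-3-methoxy-2,4-dimethylphenol
Product: 12 6-bromo-2-hydroxy-4-methoxy-3,5-dimethylbenzaldehyde
Conditions: MgCl2, Et3N, (CH2O)n, MeCN, reflux
Reagents that add atoms: paraformaldehyde (as formaldehyde), C=O
Why: Magnesium-mediated ortho-formylation of a phenol (Casnati–Skattebøl reaction), in which the magnesium phenoxide delivers formaldehyde to the single free ortho carbon, which is also para to the methoxy group, and a second formaldehyde oxidises the hydroxymethyl intermediate to the aldehyde.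

Step 7
Reactants: 12 6-bromo-2-hydroxy-4-methoxy-3,5-dimethylbenzaldehyde
Product: 13 2-(benzyloxy)-6-bromo-4-methoxy-3,5-dimethylbenzaldehyde
Conditions: BnBr, K2CO3, DMF, 50 °C
Reagents that add atoms: benzyl bromide, BrCc1ccccc1
Why: Williamson etherification of the salicylaldehyde hydroxyl, which masks the C5 oxygen as a benzyl ether that withstands enolates, carbonate, fluoride and Dess–Martin oxidation.

Step 8
Reactants: 4 1-[2,5-bis(benzyloxy)-4-methoxyphenyl]ethan-1-one; 13 2-(benzyloxy)-6-bromo-4-methoxy-3,5-dimethylbenzaldehyde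
Product: 15 rac-3-[2-(benzyloxy)-6-bromo-4-methoxy-3,5-dimethylphenyl]-1-[2,5-bis(benzyloxy)-4-methoxyphenyl]-3-hydroxypropan-1-one, via lithium enolate 14 (not isolated)
Conditions: LiN(SiMe3)2, THF, −78 °C; then 13, −78 °C; AcOH quench at −78 °C
Reagents that add atoms: none
Why: Directed aldol addition of the preformed lithium enolate of methyl ketone 4 to the non-enolisable aldehyde 13 with cold protonation to suppress retro-aldol cleavage and dehydration, the new carbinol centre (the future C4) being formed without control because it ends as a carbonyl.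

Step 9
Reactants: 15 rac-3-[2-(benzyloxy)-6-bromo-4-methoxy-3,5-dimethylphenyl]-1-[2,5-bis(benzyloxy)-4-methoxyphenyl]-3-hydroxypropan-1-one
Product: 16 rac-3-[2-(benzyloxy)-6-bromo-4-methoxy-3,5-dimethylphenyl]-1-[2,5-bis(benzyloxy)-4-methoxyphenyl]-3-[(tert-butyldimethylsilyl)oxy]propan-1-one
Conditions: TBSOTf, 2,6-lutidine, CH2Cl2, −78 to 0 °C
Reagents that add atoms: tert-butyldimethylsilyl trifluoromethanesulfonate, CC(C)(C)[Si](C)(C)OS(=O)(=O)C(F)(F)F
Why: Silylation of the hindered benzylic alcohol with a silyl triflate and a hindered pyridine base is fast at low temperature, so neither enol silylation nor β-elimination should compete, and the silyl ether blocks retro-aldol cleavage and enone formation in the later basic steps.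

Step 10
Reactants: 16 rac-3-[2-(benzyloxy)-6-bromo-4-methoxy-3,5-dimethylphenyl]-1-[2,5-bis(benzyloxy)-4-methoxyphenyl]-3-[(tert-butyldimethylsilyl)oxy]propan-1-one
Product: 17 (1S)-1-[2,5-bis(benzyloxy)-4-methoxyphenyl]-3-[2-(benzyloxy)-6-bromo-4-methoxy-3,5-dimethylphenyl]-3-[(tert-butyldimethylsilyl)oxy]propan-1-ol (both C3 epimers)
Conditions: RuCl[(S,S)-TsDPEN](p-cymene) (2 mol%), HCO2H/Et3N (5:2), CH2Cl2, 30 °C
Reagents that add atoms: none
Why: Noyori asymmetric transfer hydrogenation of an aryl alkyl ketone, in which the ruthenium hydride of the (S,S)-TsDPEN complex delivers hydride and proton through a six-membered transition state whose face is fixed by a CH/π contact between the cymene ligand and ring B, which by analogy with acetophenone should give the (1S)-carbinol under catalyst control whatever the configuration at the remote silyloxy carbon.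

Step 11
Reactants: 17 (1S)-1-[2,5-bis(benzyloxy)-4-methoxyphenyl]-3-[2-(benzyloxy)-6-bromo-4-methoxy-3,5-dimethylphenyl]-3-[(tert-butyldimethylsilyl)oxy]propan-1-ol (both C3 epimers)
Product: 18 (2S)-5-(benzyloxy)-2-[2,5-bis(benzyloxy)-4-methoxyphenyl]-4-[(tert-butyldimethylsilyl)oxy]-7-methoxy-6,8-dimethylchromane (both C4 epimers)
Conditions: [Pd(allyl)Cl]2 (2.5 mol%), RockPhos (2-di-tert-butylphosphino-3-methoxy-6-methyl-2',4',6'-triisopropylbiphenyl, 7.5 mol%), Cs2CO3, toluene, 90 °C
Reagents that add atoms: none
Why: Zerovalent palladium formed from [Pd(allyl)Cl]2 and the bulky biarylphosphine adds oxidatively into the C8a–Br bond, the carbinol is deprotonated by Cs2CO3 on the divalent arylpalladium bromide to give a seven-membered aryl(alkoxo)palladium chelate, and C–O reductive elimination forms O1–C8a. The closest known reaction type is the intramolecular palladium-catalysed etherification of aryl bromides carrying a tethered secondary alcohol (Buchwald–Hartwig C–O coupling), which gives chromans without loss of configuration at the carbinol. The pyran ring closes as a six-membered ring, formally 6-exo at the arene carbon, by ring contraction of the seven-membered palladacycle. No stereocentre is created: the C2 configuration is that set in step 10 and is retained because only the O–H and C8a–Br bonds are broken. The selectivity required is reductive elimination over β-hydride elimination of the palladium alkoxide, which would give the aryl ketone and the debrominated arene; the large ligand together with the two ortho substituents at C8a (the C8 methyl and the C4a side chain) crowds the metal and speeds reductive elimination, and the silyl ether at C4 rules out base-induced retro-aldol cleavage or elimination.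

Step 12
Reactants: 18 (2S)-5-(benzyloxy)-2-[2,5-bis(benzyloxy)-4-methoxyphenyl]-4-[(tert-butyldimethylsilyl)oxy]-7-methoxy-6,8-dimethylchromane (both C4 epimers)
Product: 19 (2S)-5-(benzyloxy)-2-[2,5-bis(benzyloxy)-4-methoxyphenyl]-7-methoxy-6,8-dimethylchroman-4-ol (both C4 epimers)
Conditions: Bu4NF, THF, 0 °C to rt
Reagents that add atoms: none
Why: Fluoride-mediated desilylation driven by Si–F bond formation, to which the benzyl ethers, the aryl ethers and the C2–O bond are inert.

Step 13
Reactants: 19 (2S)-5-(benzyloxy)-2-[2,5-bis(benzyloxy)-4-methoxyphenyl]-7-methoxy-6,8-dimethylchroman-4-ol (both C4 epimers)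
Product: 20 (2S)-5-(benzyloxy)-2-[2,5-bis(benzyloxy)-4-methoxyphenyl]-7-methoxy-6,8-dimethylchroman-4-one
Conditions: Dess–Martin periodinane, CH2Cl2, 0 °C to rt
Reagents that add atoms: none
Why: Dess–Martin oxidation of the secondary benzylic alcohol under near-neutral, base-free conditions converts both C4 epimers into one ketone and avoids the retro-oxa-Michael ring opening of the flavanone that would scramble C2.

Step 14
Reactants: 20 (2S)-5-(benzyloxy)-2-[2,5-bis(benzyloxy)-4-methoxyphenyl]-7-methoxy-6,8-dimethylchroman-4-one
Product: 21 (2S)-2-(2,5-dihydroxy-4-methoxyphenyl)-5-hydroxy-7-methoxy-6,8-dimethylchroman-4-one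
Conditions: H2 (1 atm), 10% Pd/C, EtOAc, rt
Reagents that add atoms: none
Why: Catalytic hydrogenolysis of the three aryl benzyl ethers under neutral conditions, the usual way to unmask benzyl-protected flavanones, should be faster than cleavage of the ring O1–C2 bond or reduction of the chelated C4 carbonyl if the reaction is stopped once the benzyl ethers are consumed.

Step 15
Reactants: 21 (2S)-2-(2,5-dihydroxy-4-methoxyphenyl)-5-hydroxy-7-methoxy-6,8-dimethylchroman-4-one
Product: 22 (2S)-5-hydroxy-7-methoxy-2-(4-methoxy-3,6-dioxocyclohexa-1,4-dien-1-yl)-6,8-dimethylchroman-4-one (CNP0208927.1)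
Conditions: Ag2O, Et2O/CH2Cl2, rt
Reagents that add atoms: none
Why: Mild two-electron oxidation of the para-hydroquinone of ring B to the 1,4-benzoquinone by silver oxide, which should leave untouched the ring A phenol (hydrogen-bonded to the C4 carbonyl and without a para oxygen partner) and the C2 stereocentre.

**Compound list**

1 | 2'-hydroxy-4'-methoxyacetophenone (paeonol) | CC(=O)c1ccc(OC)cc1O | starting material
2 | potassium 5-acetyl-4-hydroxy-2-methoxyphenyl sulfate (not isolated) | CC(=O)c1cc(OS(=O)(=O)[O-])c(OC)cc1O.[K+] | intermediate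
3 | 2',5'-dihydroxy-4'-methoxyacetophenone | CC(=O)c1cc(O)c(OC)cc1O | intermediate
4 | 1-[2,5-bis(benzyloxy)-4-methoxyphenyl]ethan-1-one | CC(=O)c1cc(OCc2ccccc2)c(OC)cc1OCc1ccccc1 | intermediate
5 | 4-methoxy-3,5-dimethylaniline | COc1c(C)cc(N)cc1C | starting material
6 | 2,6-dibromo-4-methoxy-3,5-dimethylaniline | COc1c(C)c(Br)c(N)c(Br)c1C | intermediate
7 | 2,6-dibromo-4-methoxy-3,5-dimethylbenzenediazonium hydrogensulfate (not isolated) | COc1c(C)c(Br)c([N+]#N)c(Br)c1C.OS(=O)(=O)[O-] | intermediate
8 | 1,5-dibromo-3-methoxy-2,4-dimethylbenzene | COc1c(C)c(Br)cc(Br)c1C | intermediate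
9 | (5-bromo-3-methoxy-2,4-dimethylphenyl)lithium (not isolated) | [Li]c1cc(Br)c(C)c(OC)c1C | intermediate
10 | lithium (5-bromo-3-methoxy-2,4-dimethylphenyl)trimethoxyborate (not isolated) | [Li+].CO[B-](OC)(OC)c1cc(Br)c(C)c(OC)c1C | intermediate
11 | 5-bromo-3-methoxy-2,4-dimethylphenol | Oc1cc(Br)c(C)c(OC)c1C | intermediate
12 | 6-bromo-2-hydroxy-4-methoxy-3,5-dimethylbenzaldehyde | O=Cc1c(O)c(C)c(OC)c(C)c1Br | intermediate
13 | 2-(benzyloxy)-6-bromo-4-methoxy-3,5-dimethylbenzaldehyde | O=Cc1c(OCc2ccccc2)c(C)c(OC)c(C)c1Br | intermediate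
14 | lithium 1-[2,5-bis(benzyloxy)-4-methoxyphenyl]ethen-1-olate (not isolated) | [Li]OC(=C)c1cc(OCc2ccccc2)c(OC)cc1OCc1ccccc1 | intermediate
15 | rac-3-[2-(benzyloxy)-6-bromo-4-methoxy-3,5-dimethylphenyl]-1-[2,5-bis(benzyloxy)-4-methoxyphenyl]-3-hydroxypropan-1-one | COc1cc(OCc2ccccc2)c(cc1OCc1ccccc1)C(=O)CC(O)c1c(Br)c(C)c(OC)c(C)c1OCc1ccccc1 | intermediate
16 | rac-3-[2-(benzyloxy)-6-bromo-4-methoxy-3,5-dimethylphenyl]-1-[2,5-bis(benzyloxy)-4-methoxyphenyl]-3-[(tert-butyldimethylsilyl)oxy]propan-1-one | COc1cc(OCc2ccccc2)c(cc1OCc1ccccc1)C(=O)CC(O[Si](C)(C)C(C)(C)C)c1c(Br)c(C)c(OC)c(C)c1OCc1ccccc1 | intermediate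
17 | (1S)-1-[2,5-bis(benzyloxy)-4-methoxyphenyl]-3-[2-(benzyloxy)-6-bromo-4-methoxy-3,5-dimethylphenyl]-3-[(tert-butyldimethylsilyl)oxy]propan-1-ol, both C3 epimers (precursor of the key step) | COc1cc(OCc2ccccc2)c(cc1OCc1ccccc1)[C@@H](O)CC(O[Si](C)(C)C(C)(C)C)c1c(Br)c(C)c(OC)c(C)c1OCc1ccccc1 | intermediate
18 | (2S)-5-(benzyloxy)-2-[2,5-bis(benzyloxy)-4-methoxyphenyl]-4-[(tert-butyldimethylsilyl)oxy]-7-methoxy-6,8-dimethylchromane, both C4 epimers (product of the key step) | COc1cc(OCc2ccccc2)c(cc1OCc1ccccc1)[C@@H]3CC(O[Si](C)(C)C(C)(C)C)c4c(OCc5ccccc5)c(C)c(OC)c(C)c4O3 | intermediate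
19 | (2S)-5-(benzyloxy)-2-[2,5-bis(benzyloxy)-4-methoxyphenyl]-7-methoxy-6,8-dimethylchroman-4-ol, both C4 epimers | COc1cc(OCc2ccccc2)c(cc1OCc1ccccc1)[C@@H]3CC(O)c4c(OCc5ccccc5)c(C)c(OC)c(C)c4O3 | intermediate
20 | (2S)-5-(benzyloxy)-2-[2,5-bis(benzyloxy)-4-methoxyphenyl]-7-methoxy-6,8-dimethylchroman-4-one | COc1cc(OCc2ccccc2)c(cc1OCc1ccccc1)[C@@H]3CC(=O)c4c(OCc5ccccc5)c(C)c(OC)c(C)c4O3 | intermediate
21 | (2S)-2-(2,5-dihydroxy-4-methoxyphenyl)-5-hydroxy-7-methoxy-6,8-dimethylchroman-4-one | COc1cc(O)c(cc1O)[C@@H]3CC(=O)c4c(O)c(C)c(OC)c(C)c4O3 | intermediate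
22 | (2S)-5-hydroxy-7-methoxy-2-(4-methoxy-3,6-dioxocyclohexa-1,4-dien-1-yl)-6,8-dimethylchroman-4-one | COC1=CC(=O)C([C@@H]2CC(=O)c3c(O)c(C)c(OC)c(C)c3O2)=CC1=O | target

**Step count**

Total: 15 steps. Longest linear sequence: 13 steps (steps 3 to 15, from aniline 5); the ring B branch (steps 1 and 2) joins at step 8.

**Steps most likely to fail**

Step 11 (key step). After oxidative addition at the doubly ortho-substituted C8a–Br bond, β-hydride elimination of the palladium alkoxide may outrun C–O reductive elimination, which would oxidise the carbinol and reduce the arene, or oxidative addition may stall. The fallback closes the same ring through the other ether bond, O1–C2, by a Mitsunobu reaction with inversion.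
- From 16, transfer hydrogenation with the enantiomeric catalyst RuCl[(R,R)-TsDPEN](p-cymene) in HCO2H/Et3N would give (1R)-1-[2,5-bis(benzyloxy)-4-methoxyphenyl]-3-[2-(benzyloxy)-6-bromo-4-methoxy-3,5-dimethylphenyl]-3-[(tert-butyldimethylsilyl)oxy]propan-1-ol F1.
- Miyaura borylation of the bromide (Pd(OAc)2, SPhos, B2pin2, KOAc, dioxane, 90 °C) would give the C8a pinacol boronate F2.
- Oxidation with NaBO3·4H2O in THF/H2O would give the C8a phenol F3.
- PPh3 and DIAD in toluene at 0 °C would then let the phenol displace the activated (R)-carbinol with inversion, which returns to the route at 18.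
- The weak point of this detour is ionisation at the electron-rich benzylic carbon, which the non-polar solvent and low temperature are meant to limit.

Step 14. Over-reduction may occur while the last benzyl ether is still being removed: hydrogenolytic opening of the benzylic O1–C2 bond to a dihydrochalcone, or reduction of the C4 carbonyl. The fallback is a non-reductive Lewis acid debenzylation. From 20, BCl3 with pentamethylbenzene as benzyl cation scavenger in CH2Cl2 at −78 °C would cleave the three benzyl ethers and give 21 directly, where the route is rejoined. This detour makes no compound outside the list (F0).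

Step 10. Facial selectivity may be poor because of the ortho-benzyloxy group of ring B, the two C3 epimers may react at different rates, or the amine may induce β-elimination of silanol to the enone. The fallback replaces the metal-hydride transfer catalysis by a borane reduction steered by a chiral Lewis acid (Corey–Bakshi–Shibata reduction), which is base-free and differentiates the aryl and methylene flanks by size. From 16, (R)-2-methyl-CBS-oxazaborolidine and BH3·SMe2 in THF at −20 °C, followed by methanol work-up, should give 17, where the route is rejoined. This detour makes no compound outside the list (F0).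

**Further compounds**

F1 | step 11 | (1R)-1-[2,5-bis(benzyloxy)-4-methoxyphenyl]-3-[2-(benzyloxy)-6-bromo-4-methoxy-3,5-dimethylphenyl]-3-[(tert-butyldimethylsilyl)oxy]propan-1-ol (both C3 epimers) | COc1cc(OCc2ccccc2)c(cc1OCc1ccccc1)[C@H](O)CC(O[Si](C)(C)C(C)(C)C)c1c(Br)c(C)c(OC)c(C)c1OCc1ccccc1
F2 | step 11 | (1R)-1-[2,5-bis(benzyloxy)-4-methoxyphenyl]-3-[2-(benzyloxy)-4-methoxy-3,5-dimethyl-6-(4,4,5,5-tetramethyl-1,3,2-dioxaborolan-2-yl)phenyl]-3-[(tert-butyldimethylsilyl)oxy]propan-1-ol (both C3 epimers) | COc1cc(OCc2ccccc2)c(cc1OCc1ccccc1)[C@H](O)CC(O[Si](C)(C)C(C)(C)C)c1c(B2OC(C)(C)C(C)(C)O2)c(C)c(OC)c(C)c1OCc1ccccc1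
F3 | step 11 | 3-(benzyloxy)-2-[(3R)-3-[2,5-bis(benzyloxy)-4-methoxyphenyl]-1-[(tert-butyldimethylsilyl)oxy]-3-hydroxypropyl]-5-methoxy-4,6-dimethylphenol (both epimers at the silyloxy carbon) | COc1cc(OCc2ccccc2)c(cc1OCc1ccccc1)[C@H](O)CC(O[Si](C)(C)C(C)(C)C)c1c(O)c(C)c(OC)c(C)c1OCc1ccccc1
F0 | step 14 | none | none
F0 | step 10 | none | none
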